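**Plan**

- Retrosynthesis: the 21 benzyl ethers and 4 aryl bromides are removed last. Ring C of the lower flavan unit is then cut at C3–C4 and O1–C2, then the upper C4–middle C6 bond, then the middle C4–aryl bond to a capped phloroglucinol monophenol.
- Enabling feature: ring C of the lower unit is a 2-aryl-3-acyloxychroman fused to phloroglucinol ring A. O1–C8a–C4a–C4 is therefore a latent ortho-quinone methide, and C2–C3 with its gallate is the (Z)-enol gallate of a 4-oxygenated styrene.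
- Forward: (−)-epicatechin gives one C4-activated, galloylated monomer, brominated once (middle unit) or twice (upper unit). The middle unit is C-arylated by 4-bromo-3,5-bis(benzyloxy)phenol, the phenol is ortho-formylated, the upper unit is joined at C6, the aldehyde is reduced, and the cycloaddition closes the lower ring C with its gallate in place.
- Bromine caps direct both interflavan bonds (4→6, then 4→8 by construction), stop oligomerisation and shield the quinone methide. They leave in the final hydrogenolysis.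
- Stereochemistry: upper and middle units come from (2R,3R)-epicatechin. Both C4 centres arise by attack anti to the 3-O-gallate (4β). The lower C2/C3 cis relation comes from the (Z)-alkene and its absolute sense from a chiral Brønsted acid.

Key step: step 13

Assumption: the N-triflylphosphoramide is taken as whichever enantiomer delivers the (2R,3R) sense at the new centres.

**Step 1**
Reactants: 1 (−)-epicatechin
Product: 2 5,7,3',4'-tetra-O-benzyl-(−)-epicatechin
Conditions: BnBr (4.4 equiv), K2CO3, DMF, 0 °C to rt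
Reagents that add atoms: benzyl bromide, BrCc1ccccc1
Why: Williamson etherification under carbonate should alkylate the four phenols and leave the secondary 3-OH and both stereocentres untouched.

**Step 2**
Reactants: 2 5,7,3',4'-tetra-O-benzyl-(−)-epicatechin
Product: 3 5,7,3',4'-tetra-O-benzyl-4β-(2-ethoxyethoxy)epicatechin
Conditions: DDQ (2 equiv), 2-ethoxyethanol (5 equiv), CH2Cl2, rt
Reagents that add atoms: 2-ethoxyethanol, CCOCCO
Why: DDQ benzylic oxidation removes hydride from C4 to give a cation stabilised by ring A, which the alcohol should trap anti to the cis 2-aryl and 3-OH groups (4β, 3,4-trans).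

**Step 3**
Reactants: 3 5,7,3',4'-tetra-O-benzyl-4β-(2-ethoxyethoxy)epicatechin; 4 3,4,5-tris(benzyloxy)benzoic acid
Product: 5 5,7,3',4'-tetra-O-benzyl-4β-(2-ethoxyethoxy)epicatechin 3-O-[3,4,5-tris(benzyloxy)benzoate]
Conditions: DCC, DMAP, CH2Cl2, rt
Reagents that add atoms: none
Why: Steglich esterification should acylate the secondary 3-OH with retention, since no bond to a stereocentre is broken.

**Step 4**
Reactants: 5 5,7,3',4'-tetra-O-benzyl-4β-(2-ethoxyethoxy)epicatechin 3-O-[3,4,5-tris(benzyloxy)benzoate]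
Product: 6 8-bromo derivative of 5 (middle-unit electrophile)
Conditions: NBS (1.05 equiv), NaHCO3, CH2Cl2, −78 to −20 °C
Reagents that add atoms: N-bromosuccinimide, O=C1CCC(=O)N1Br
Why: electrophilic aromatic bromination should take place at C8, the most nucleophilic position of ring A, and NBS releases no acid, so the C4 ether should survive.

**Step 5**
Reactants: 5 5,7,3',4'-tetra-O-benzyl-4β-(2-ethoxyethoxy)epicatechin 3-O-[3,4,5-tris(benzyloxy)benzoate]
Product: 7 6,8-dibromo derivative of 5 (upper-unit electrophile)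
Conditions: NBS (2.3 equiv), NaHCO3, CH2Cl2, 0 °C to rt
Reagents that add atoms: N-bromosuccinimide, O=C1CCC(=O)N1Br
Why: a second equivalent should brominate C6 of the still trioxygenated ring A before the dialkoxy ring B or the ester-deactivated gallate ring reacts.

**Step 6**
Reactants: 8 3,5-bis(benzyloxy)phenol
Product: 9 4-bromo-3,5-bis(benzyloxy)phenol
Conditions: NBS (1.0 equiv), DMF, −40 to 0 °C
Reagents that add atoms: N-bromosuccinimide, O=C1CCC(=O)N1Br
Why: electrophilic bromination in a polar aprotic solvent should favour the position para to the free OH (the strongest donor, ortho to both ethers), as hydrogen-bond-directed ortho delivery is suppressed.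

**Step 7**
Reactants: 6 8-bromo derivative of 5; 9 4-bromo-3,5-bis(benzyloxy)phenol (3 equiv)
Product: 10 8-bromo-5,7,3',4'-tetra-O-benzyl-4β-[3-bromo-2,4-bis(benzyloxy)-6-hydroxyphenyl]epicatechin 3-O-[3,4,5-tris(benzyloxy)benzoate]
Conditions: BF3·OEt2 (0.3 equiv), 4 Å MS, CH2Cl2, −78 to −30 °C
Reagents that add atoms: none
Why: Friedel–Crafts-type arylation of the Lewis-acid-generated C4 cation can only occur ortho to the phenol OH (para is capped, the two ortho sites are equivalent) and should come anti to the 3-O-gallate to set 4β.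

**Step 8**
Reactants: 10 the 4β-aryl adduct
Product: 11 8-bromo-5,7,3',4'-tetra-O-benzyl-4β-[3-bromo-2,4-bis(benzyloxy)-5-formyl-6-hydroxyphenyl]epicatechin 3-O-[3,4,5-tris(benzyloxy)benzoate]
Conditions: MgCl2, Et3N, (CH2O)n, THF, reflux
Reagents that add atoms: paraformaldehyde (formaldehyde), C=O
Why: Casnati–Skattebøl ortho-formylation delivers formaldehyde through the magnesium phenoxide to the only free ortho position and a second formaldehyde oxidises the benzylic alkoxide, so only the phenolic ring should react.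

**Step 9**
Reactants: 11 the salicylaldehyde; 7 6,8-dibromo derivative of 5 (1.5 equiv)
Product: 12 [6,8-dibromo-hepta-O-benzyl-epicatechin gallate]-(4β→6)-[8-bromo-hepta-O-benzyl-epicatechin gallate] carrying at C4β of the lower flavan the 3-bromo-2,4-bis(benzyloxy)-5-formyl-6-hydroxyphenyl group
Conditions: TMSOTf (0.5 equiv), 4 Å MS, CH2Cl2, −78 to −20 °C
Reagents that add atoms: none
Why: Lewis-acid flavan C4-cation arylation with a C8 halogen cap should go to C6 of the middle unit, the only open phloroglucinol position (7 is blocked at C6 and C8, the phenolic ring is fully substituted and deactivated by the aldehyde), with attack anti to the 3-O-gallate giving 4β.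

**Step 10**
Reactants: 12 the trimer-precursor aldehyde
Product: 13 the corresponding 3-bromo-2,4-bis(benzyloxy)-6-hydroxy-5-(hydroxymethyl)phenyl compound (ortho-hydroxybenzyl alcohol)
Conditions: NaBH4, THF/EtOH, −20 °C; pH 7 phosphate buffer work-up; used at once
Reagents that add atoms: none
Why: borohydride reduction should be chemoselective for the aldehyde over aryl esters and aryl bromides, and low temperature with neutral work-up should limit premature quinone methide formation.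

**Step 11**
Reactants: 14 3,4-bis(benzyloxy)benzaldehyde
Product: 15 4-ethynyl-1,2-bis(benzyloxy)benzene
Conditions: dimethyl (1-diazo-2-oxopropyl)phosphonate, K2CO3, MeOH/THF, rt
Reagents that add atoms: dimethyl (1-diazo-2-oxopropyl)phosphonate, COP(=O)(OC)C(=[N+]=[N-])C(C)=O
Why: Seyferth–Gilbert homologation with the Ohira–Bestmann reagent should convert the aryl aldehyde into the terminal alkyne through the alkylidene carbene 1,2-shift.

**Step 12**
Reactants: 15 4-ethynyl-1,2-bis(benzyloxy)benzene; 4 3,4,5-tris(benzyloxy)benzoic acid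
Product: 16 (Z)-2-[3,4-bis(benzyloxy)phenyl]ethenyl 3,4,5-tris(benzyloxy)benzoate
Conditions: [RuCl2(p-cymene)]2 (1 mol %), P(4-ClC6H4)3 (3 mol %), DMAP (4 mol %), toluene, 60 °C
Reagents that add atoms: none
Why: ruthenium-catalysed anti-Markovnikov addition of a carboxylic acid to a terminal alkyne proceeds through a vinylidene and should deliver the (Z)-enol ester kinetically.

**Step 13**
Reactants: 13 the ortho-hydroxybenzyl alcohol; 16 the (Z)-enol gallate (3 equiv)
Product: 18 [6,8-dibromo-epicatechin gallate]-(4β→6)-[8-bromo-epicatechin gallate]-(4β→8)-[6-bromo-epicatechin gallate] henicosa-O-benzyl ether, via ortho-quinone methide 17 (not isolated)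
Conditions: 3,3'-bis(2,4,6-triisopropylphenyl)-1,1'-binaphthyl-2,2'-diyl N-triflylphosphoramide (10 mol %, enantiomer chosen for the configuration of 18), 5 Å MS, CH2Cl2, −40 to −10 °C
Reagents that add atoms: none
Why: Proposed new method: the chiral acid ionises the 2,4,6-trioxygenated ortho-hydroxybenzyl alcohol 13, with loss of water, to the ortho-quinone methide 17 (O=C8a–C4a=C4H2 of the lower ring A), which as an ion-paired oxa-diene undergoes an inverse-electron-demand hetero-Diels–Alder reaction with enol gallate 16, C3–C4 bond formation running ahead of O1–C2 bond formation. The closest known reaction type is the chiral Brønsted-acid-catalysed (4+2) cycloaddition of ortho-quinone methides, generated from ortho-hydroxybenzyl alcohols, with styrenes to give 2-arylchromans; an acyloxy group on the styrene, an unsubstituted methide carbon and a polyflavanyl substrate lie beyond it. Ring C of the lower unit closes by intermolecular (4+2) cycloaddition, its second bond amounting to a 6-exo-trig capture of the para-benzyloxy-stabilised benzylic cation by the phenolic oxygen. The 2,3-cis relation should follow from suprafacial addition to the (Z)-alkene, and the absolute (2R,3R) sense is to be imposed by the chiral phosphoramide anion hydrogen-bonded to the quinone methide oxygen, which selects the alkene face; endo or exo approach is of no consequence because C4 is a methylene. Regiochemistry (acyloxy carbon to C4, aryl carbon to O1) is secured by the 3,4-bis(benzyloxy)phenyl group, whose para-benzyloxy oxygen is a far better cation-stabilising donor than the acyloxy group. Chemoselectivity rests on the substrate: the only free phenol is O1, flanked by C8 (flavanyl) and C4a, so only one quinone methide and only the 4→8 connectivity can arise, and every other nucleophilic position of the three phloroglucinol rings carries bromine, so Friedel–Crafts self-condensation is blocked.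

**Step 14**
Reactants: 18 the tetrabromo henicosa-O-benzyl trimer
Product: 19 epicatechin-3-O-gallate-(4β→6)-epicatechin-3-O-gallate-(4β→8)-epicatechin-3-O-gallate (target)
Conditions: H2 (1 atm), Pd(OH)2/C, NaOAc, THF/MeOH/H2O, rt
Reagents that add atoms: none
Why: catalytic hydrogenolysis should cleave all 21 benzyl ethers and the four aryl C–Br bonds in one operation while the esters, the interflavan bonds and all stereocentres stay intact, the acetate buffering the HBr formed.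

**Compound list**

1 | (−)-epicatechin, (2R,3R) | O[C@@H]1Cc2c(O)cc(O)cc2O[C@@H]1c1ccc(O)c(O)c1 | starting material

2 | 5,7,3',4'-tetra-O-benzyl-(−)-epicatechin | O[C@@H]1Cc2c(OCc3ccccc3)cc(OCc3ccccc3)cc2O[C@@H]1c1ccc(OCc2ccccc2)c(OCc2ccccc2)c1 | intermediate

3 | 5,7,3',4'-tetra-O-benzyl-4β-(2-ethoxyethoxy)epicatechin (2,3-cis-3,4-trans) | O[C@@H]1[C@@H](OCCOCC)c2c(OCc3ccccc3)cc(OCc3ccccc3)cc2O[C@@H]1c1ccc(OCc2ccccc2)c(OCc2ccccc2)c1 | intermediate

4 | 3,4,5-tris(benzyloxy)benzoic acid | O=C(O)c1cc(OCc2ccccc2)c(OCc2ccccc2)c(OCc2ccccc2)c1 | starting material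

5 | 5,7,3',4'-tetra-O-benzyl-4β-(2-ethoxyethoxy)epicatechin 3-O-[3,4,5-tris(benzyloxy)benzoate] | O=C(O[C@@H]1[C@@H](OCCOCC)c2c(OCc3ccccc3)cc(OCc3ccccc3)cc2O[C@@H]1c1ccc(OCc2ccccc2)c(OCc2ccccc2)c1)c1cc(OCc2ccccc2)c(OCc2ccccc2)c(OCc2ccccc2)c1 | intermediate

6 | 8-bromo derivative of 5 | O=C(O[C@@H]1[C@@H](OCCOCC)c2c(OCc3ccccc3)cc(OCc3ccccc3)c(Br)c2O[C@@H]1c1ccc(OCc2ccccc2)c(OCc2ccccc2)c1)c1cc(OCc2ccccc2)c(OCc2ccccc2)c(OCc2ccccc2)c1 | intermediate

7 | 6,8-dibromo derivative of 5 | O=C(O[C@@H]1[C@@H](OCCOCC)c2c(OCc3ccccc3)c(Br)c(OCc3ccccc3)c(Br)c2O[C@@H]1c1ccc(OCc2ccccc2)c(OCc2ccccc2)c1)c1cc(OCc2ccccc2)c(OCc2ccccc2)c(OCc2ccccc2)c1 | intermediate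

8 | 3,5-bis(benzyloxy)phenol | Oc1cc(OCc2ccccc2)cc(OCc2ccccc2)c1 | starting material

9 | 4-bromo-3,5-bis(benzyloxy)phenol | Oc1cc(OCc2ccccc2)c(Br)c(OCc2ccccc2)c1 | intermediate

10 | 8-bromo-5,7,3',4'-tetra-O-benzyl-4β-[3-bromo-2,4-bis(benzyloxy)-6-hydroxyphenyl]epicatechin 3-O-[3,4,5-tris(benzyloxy)benzoate] | O=C(O[C@@H]1[C@@H](c2c(OCc3ccccc3)c(Br)c(OCc3ccccc3)cc2O)c2c(OCc3ccccc3)cc(OCc3ccccc3)c(Br)c2O[C@@H]1c1ccc(OCc2ccccc2)c(OCc2ccccc2)c1)c1cc(OCc2ccccc2)c(OCc2ccccc2)c(OCc2ccccc2)c1 | intermediate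

11 | 8-bromo-5,7,3',4'-tetra-O-benzyl-4β-[3-bromo-2,4-bis(benzyloxy)-5-formyl-6-hydroxyphenyl]epicatechin 3-O-[3,4,5-tris(benzyloxy)benzoate] | O=C(O[C@@H]1[C@@H](c2c(OCc3ccccc3)c(Br)c(OCc3ccccc3)c(C=O)c2O)c2c(OCc3ccccc3)cc(OCc3ccccc3)c(Br)c2O[C@@H]1c1ccc(OCc2ccccc2)c(OCc2ccccc2)c1)c1cc(OCc2ccccc2)c(OCc2ccccc2)c(OCc2ccccc2)c1 | intermediate

12 | 4β→6 dimer: upper unit 6,8-dibromo, lower unit 8-bromo with the 3-bromo-2,4-bis(benzyloxy)-5-formyl-6-hydroxyphenyl group at C4β, all other phenols benzylated, both 3-O-tribenzylgallates | O=C(O[C@@H]1[C@@H](c2c(OCc4ccccc4)c(Br)c3c(c2OCc2ccccc2)[C@H](c2c(OCc4ccccc4)c(Br)c(OCc4ccccc4)c(C=O)c2O)[C@@H](OC(=O)c2cc(OCc4ccccc4)c(OCc4ccccc4)c(OCc4ccccc4)c2)[C@@H](c2ccc(OCc4ccccc4)c(OCc4ccccc4)c2)O3)c2c(OCc3ccccc3)c(Br)c(OCc3ccccc3)c(Br)c2O[C@@H]1c1ccc(OCc2ccccc2)c(OCc2ccccc2)c1)c1cc(OCc2ccccc2)c(OCc2ccccc2)c(OCc2ccccc2)c1 | intermediate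

13 | as 12 with CH2OH in place of CHO (ortho-hydroxybenzyl alcohol) | O=C(O[C@@H]1[C@@H](c2c(OCc4ccccc4)c(Br)c3c(c2OCc2ccccc2)[C@H](c2c(OCc4ccccc4)c(Br)c(OCc4ccccc4)c(CO)c2O)[C@@H](OC(=O)c2cc(OCc4ccccc4)c(OCc4ccccc4)c(OCc4ccccc4)c2)[C@@H](c2ccc(OCc4ccccc4)c(OCc4ccccc4)c2)O3)c2c(OCc3ccccc3)c(Br)c(OCc3ccccc3)c(Br)c2O[C@@H]1c1ccc(OCc2ccccc2)c(OCc2ccccc2)c1)c1cc(OCc2ccccc2)c(OCc2ccccc2)c(OCc2ccccc2)c1 | intermediate

14 | 3,4-bis(benzyloxy)benzaldehyde | O=Cc1ccc(OCc2ccccc2)c(OCc2ccccc2)c1 | starting material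

15 | 4-ethynyl-1,2-bis(benzyloxy)benzene | C#Cc1ccc(OCc2ccccc2)c(OCc2ccccc2)c1 | intermediate

16 | (Z)-2-[3,4-bis(benzyloxy)phenyl]ethenyl 3,4,5-tris(benzyloxy)benzoate | O=C(O/C=C\c1ccc(OCc2ccccc2)c(OCc2ccccc2)c1)c1cc(OCc2ccccc2)c(OCc2ccccc2)c(OCc2ccccc2)c1 | intermediate

17 | ortho-quinone methide from 13 (6-methylene-cyclohexa-2,4-dienone form of the lower phenolic ring) | O=C(O[C@@H]1[C@@H](c2c(OCc4ccccc4)c(Br)c3c(c2OCc2ccccc2)[C@H](C2=C(OCc4ccccc4)C(Br)=C(OCc4ccccc4)C(=C)C2=O)[C@@H](OC(=O)c2cc(OCc4ccccc4)c(OCc4ccccc4)c(OCc4ccccc4)c2)[C@@H](c2ccc(OCc4ccccc4)c(OCc4ccccc4)c2)O3)c2c(OCc3ccccc3)c(Br)c(OCc3ccccc3)c(Br)c2O[C@@H]1c1ccc(OCc2ccccc2)c(OCc2ccccc2)c1)c1cc(OCc2ccccc2)c(OCc2ccccc2)c(OCc2ccccc2)c1 | intermediate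

18 | [6,8-dibromo-epicatechin gallate]-(4β→6)-[8-bromo-epicatechin gallate]-(4β→8)-[6-bromo-epicatechin gallate] henicosa-O-benzyl ether, all units 2R,3R | O=C(O[C@@H]1[C@@H](c2c(OCc4ccccc4)c(Br)c3c(c2OCc2ccccc2)[C@H](c2c(OCc5ccccc5)c(Br)c(OCc5ccccc5)c4c2O[C@H](c2ccc(OCc5ccccc5)c(OCc5ccccc5)c2)[C@H](OC(=O)c2cc(OCc5ccccc5)c(OCc5ccccc5)c(OCc5ccccc5)c2)C4)[C@@H](OC(=O)c2cc(OCc4ccccc4)c(OCc4ccccc4)c(OCc4ccccc4)c2)[C@@H](c2ccc(OCc4ccccc4)c(OCc4ccccc4)c2)O3)c2c(OCc3ccccc3)c(Br)c(OCc3ccccc3)c(Br)c2O[C@@H]1c1ccc(OCc2ccccc2)c(OCc2ccccc2)c1)c1cc(OCc2ccccc2)c(OCc2ccccc2)c(OCc2ccccc2)c1 | intermediate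

19 | epicatechin-3-O-gallate-(4β→6)-epicatechin-3-O-gallate-(4β→8)-epicatechin-3-O-gallate | O=C(O[C@@H]1[C@@H](c2c(O)cc3c(c2O)[C@H](c2c(O)cc(O)c4c2O[C@H](c2ccc(O)c(O)c2)[C@H](OC(=O)c2cc(O)c(O)c(O)c2)C4)[C@@H](OC(=O)c2cc(O)c(O)c(O)c2)[C@@H](c2ccc(O)c(O)c2)O3)c2c(O)cc(O)cc2O[C@@H]1c1ccc(O)c(O)c1)c1cc(O)c(O)c(O)c1 | target

**Step count and risks**

Total step count: 14. Longest linear sequence: 10 steps (1, 2, 3, 4, 7, 8, 9, 10, 13, 14).

Steps most likely to fail:

1. Step 13. The catalyst may fail to override the resident stereocentres, giving poor facial selectivity. The alkene geometry may be lost through a zwitterionic intermediate, giving the 2,3-trans ring. The enol ester may react too slowly, so that the quinone methide is rehydrated or oligomerises. The fallback uses known interflavan chemistry and builds the lower unit from epicatechin. It sets out from 2. Steglich esterification with 4 (DCC, DMAP) gives 5,7,3',4'-tetra-O-benzylepicatechin 3-O-[3,4,5-tris(benzyloxy)benzoate] F1. Lewis-acid coupling of 6 with excess F1 (TMSOTf, CH2Cl2, −78 °C) should give the 4β→8 dimer F2, attack coming from the uncapped C8 of F1. NBS (1 equiv) then brominates C6 of the lower unit, whose ring A carries no deactivating bromine and is therefore the more nucleophilic of the two, to give the dimer F3. Coupling of F3 with 7 (TMSOTf) at C6 of the 8-bromo unit comes back to the route at 18.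

2. Step 9. Ionisation of the doubly brominated electrophile may be sluggish, attack by the hindered, bromine-deactivated C6 next to the C4 aryl group may be slow, and the Lewis acid may be diverted by the salicylaldehyde. The fallback forms the 4→6 bond first, at the monomer stage, by orthogonal activation. It sets out from 6. Exchange with 2,6-dimethylbenzenethiol (BF3·OEt2) gives the 4β-(2,6-dimethylphenylthio) compound F4, whose sulfide is inert to hard Lewis acids. Coupling of 7 with F4 (BF3·OEt2, −78 to −30 °C) gives the 4β→6 dimer sulfide F5. Thiophilic activation with AgBF4 in the presence of 9 gives the dimer carrying the 3-bromo-2,4-bis(benzyloxy)-6-hydroxyphenyl group F6. Ortho-formylation as in step 8 (MgCl2, Et3N, paraformaldehyde) comes back to the route at 12.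

3. Step 10. The product may be over-reduced through base-induced quinone methide formation and hydride capture, or 13 may solvolyse or decompose on work-up. The fallback avoids the free ortho-hydroxybenzyl alcohol by generating the quinone methide anionically. It sets out from 12. Boc2O with DMAP and i-Pr2NEt gives the aryl tert-butyl carbonate F7. BH3·SMe2 reduces the aldehyde without carbonate migration to the ortho-(tert-butoxycarbonyloxy)benzyl alcohol F8. Treatment with t-BuMgCl in the presence of 16 (−78 °C to rt) deprotonates the alcohol, the carbonate migrates and is expelled, and 17 is trapped in situ, coming back to the route at 18. Facial selectivity then rests on the C8 substituent alone and the diastereomers would have to be separated.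

**Further compounds**

F1 | step 13 | 5,7,3',4'-tetra-O-benzylepicatechin 3-O-[3,4,5-tris(benzyloxy)benzoate] | O=C(O[C@@H]1Cc2c(OCc3ccccc3)cc(OCc3ccccc3)cc2O[C@@H]1c1ccc(OCc2ccccc2)c(OCc2ccccc2)c1)c1cc(OCc2ccccc2)c(OCc2ccccc2)c(OCc2ccccc2)c1

F2 | step 13 | [8-bromo-hepta-O-benzyl-epicatechin gallate]-(4β→8)-[hepta-O-benzyl-epicatechin gallate] | O=C(O[C@@H]1[C@@H](c2c(OCc5ccccc5)cc(OCc5ccccc5)c4c2O[C@H](c2ccc(OCc5ccccc5)c(OCc5ccccc5)c2)[C@H](OC(=O)c2cc(OCc5ccccc5)c(OCc5ccccc5)c(OCc5ccccc5)c2)C4)c2c(OCc3ccccc3)cc(OCc3ccccc3)c(Br)c2O[C@@H]1c1ccc(OCc2ccccc2)c(OCc2ccccc2)c1)c1cc(OCc2ccccc2)c(OCc2ccccc2)c(OCc2ccccc2)c1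

F3 | step 13 | [8-bromo-hepta-O-benzyl-epicatechin gallate]-(4β→8)-[6-bromo-hepta-O-benzyl-epicatechin gallate] | O=C(O[C@@H]1[C@@H](c2c(OCc5ccccc5)c(Br)c(OCc5ccccc5)c4c2O[C@H](c2ccc(OCc5ccccc5)c(OCc5ccccc5)c2)[C@H](OC(=O)c2cc(OCc5ccccc5)c(OCc5ccccc5)c(OCc5ccccc5)c2)C4)c2c(OCc3ccccc3)cc(OCc3ccccc3)c(Br)c2O[C@@H]1c1ccc(OCc2ccccc2)c(OCc2ccccc2)c1)c1cc(OCc2ccccc2)c(OCc2ccccc2)c(OCc2ccccc2)c1

F4 | step 9 | 8-bromo-5,7,3',4'-tetra-O-benzyl-4β-(2,6-dimethylphenylthio)epicatechin 3-O-[3,4,5-tris(benzyloxy)benzoate] | O=C(O[C@@H]1[C@@H](Sc2c(C)cccc2C)c2c(OCc3ccccc3)cc(OCc3ccccc3)c(Br)c2O[C@@H]1c1ccc(OCc2ccccc2)c(OCc2ccccc2)c1)c1cc(OCc2ccccc2)c(OCc2ccccc2)c(OCc2ccccc2)c1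

F5 | step 9 | [6,8-dibromo-hepta-O-benzyl-epicatechin gallate]-(4β→6)-[8-bromo-4β-(2,6-dimethylphenylthio)-hepta-O-benzyl-epicatechin gallate] | O=C(O[C@@H]1[C@@H](c2c(OCc4ccccc4)c(Br)c3c(c2OCc2ccccc2)[C@H](Sc2c(C)cccc2C)[C@@H](OC(=O)c2cc(OCc4ccccc4)c(OCc4ccccc4)c(OCc4ccccc4)c2)[C@@H](c2ccc(OCc4ccccc4)c(OCc4ccccc4)c2)O3)c2c(OCc3ccccc3)c(Br)c(OCc3ccccc3)c(Br)c2O[C@@H]1c1ccc(OCc2ccccc2)c(OCc2ccccc2)c1)c1cc(OCc2ccccc2)c(OCc2ccccc2)c(OCc2ccccc2)c1

F6 | step 9 | as 12 with H in place of the formyl group | O=C(O[C@@H]1[C@@H](c2c(OCc4ccccc4)c(Br)c3c(c2OCc2ccccc2)[C@H](c2c(OCc4ccccc4)c(Br)c(OCc4ccccc4)cc2O)[C@@H](OC(=O)c2cc(OCc4ccccc4)c(OCc4ccccc4)c(OCc4ccccc4)c2)[C@@H](c2ccc(OCc4ccccc4)c(OCc4ccccc4)c2)O3)c2c(OCc3ccccc3)c(Br)c(OCc3ccccc3)c(Br)c2O[C@@H]1c1ccc(OCc2ccccc2)c(OCc2ccccc2)c1)c1cc(OCc2ccccc2)c(OCc2ccccc2)c(OCc2ccccc2)c1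

F7 | step 10 | as 12 with the phenol as its tert-butyl carbonate | O=C(O[C@@H]1[C@@H](c2c(OCc4ccccc4)c(Br)c3c(c2OCc2ccccc2)[C@H](c2c(OCc4ccccc4)c(Br)c(OCc4ccccc4)c(C=O)c2OC(=O)OC(C)(C)C)[C@@H](OC(=O)c2cc(OCc4ccccc4)c(OCc4ccccc4)c(OCc4ccccc4)c2)[C@@H](c2ccc(OCc4ccccc4)c(OCc4ccccc4)c2)O3)c2c(OCc3ccccc3)c(Br)c(OCc3ccccc3)c(Br)c2O[C@@H]1c1ccc(OCc2ccccc2)c(OCc2ccccc2)c1)c1cc(OCc2ccccc2)c(OCc2ccccc2)c(OCc2ccccc2)c1

F8 | step 10 | as 13 with the phenol as its tert-butyl carbonate | O=C(O[C@@H]1[C@@H](c2c(OCc4ccccc4)c(Br)c3c(c2OCc2ccccc2)[C@H](c2c(OCc4ccccc4)c(Br)c(OCc4ccccc4)c(CO)c2OC(=O)OC(C)(C)C)[C@@H](OC(=O)c2cc(OCc4ccccc4)c(OCc4ccccc4)c(OCc4ccccc4)c2)[C@@H](c2ccc(OCc4ccccc4)c(OCc4ccccc4)c2)O3)c2c(OCc3ccccc3)c(Br)c(OCc3ccccc3)c(Br)c2O[C@@H]1c1ccc(OCc2ccccc2)c(OCc2ccccc2)c1)c1cc(OCc2ccccc2)c(OCc2ccccc2)c(OCc2ccccc2)c1
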